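One percentage point here means a hundredth of the starting material charged, and in that unit the earlier runs show how much target stands once the reaction is over.

| flask | starting material | partner | free catalyst | second catalyst | temperature | remark | time |
|---|---|---|---|---|---|---|---|
| Tuesday's | 20 mM | 19 mM | 46 µM | 2 mM | 20 °C | run made earlier |  |
| Wednesday's | 20 mM | 19 mM | 23 µM | 2 mM | 31 °C | run made earlier |  |
| Sunday's | 20 mM | 19 mM | 92 µM | 2 mM | 20 °C | run made earlier |  |
| autumn | 20 mM (fed, over 3.0 min) | 19.0 mM | 46 µM | 2.0 mM | 25 °C | all else is in the flask from the start; the feed brings no volume worth counting | 15 min |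
| winter | 20 mM | 19.0 mM (in portions, 5, over 12 min) | 46 µM | 2.0 mM | 25 °C | first portion at the start, last at 12 min | 15 min |
| summer | 20 mM (fed, over 12 min) | 19.0 mM | 46 µM | 2.0 mM |  | the addition at −5 °C, then warmed to 25 °C; the feed brings no volume worth counting | 15 min |
| spring | 20 mM | 19.0 mM (fed, over 12 min) | 46 µM | 2.0 mM | 25 °C | all else is in the flask from the start; the feed brings no volume worth counting | 15 min |
| noon | 20 mM | 19.0 mM | 46 µM | 2.0 mM | 25 °C | everything together at the start | 15 min |

- Tuesday's (time / min: target / %, starting material / %): 1.33: 13.4, 23.7; 2.50: 15.1, 7.9; 4.00: 14.7, 1.7; 5.00: 13.9, 0.4; 6.00: 15.4, 0.9; 8.00: 15.0, 0; 10.0: 14.8, 0.5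
- Wednesday's (time / min: target / %, starting material / %): 1.00: 9.9, 22.4; 3.00: 10.2, 1.4; 5.00: 10.3, 0.6; 8.00: 9.9, 0.1; 10.0: 11.5, 0.7; 15.0: 10.6, 0.5; 20.0: 10.6, 0.6
- Sunday's (time / min: target / %, starting material / %): 2.50: 15.9, 7.5; 5.00: 15.8, 0.3; 8.00: 15.1, 0.5; 10.0: 15.4, 0.4; 12.0: 15.1, 0.1; 15.0: 15.9, 0.9; 20.0: 15.4, 0

(standard deviation of a reading: 0.5 percentage points)

- the earlier runs were read with a standard deviation of 0.5 percentage points

- the best flask by amount of target, in percent of the starting material charged; "all alike" if 1.5 percentage points covers them all (autumn / winter / summer / spring / noon / all alike)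
- amount of target at the end, in percent of the starting material charged, autumn
- amount of target at the end, in percent of the starting material charged, winter
- amount of target at the end, in percent of the starting material charged, summer
- amount of target at the end, in percent of the starting material charged, spring
- amount of target at the end, in percent of the starting material charged, noon

Call the plateau the mean target from 2.50 min on in Tuesday's run, 3.00 min on in Wednesday's and 2.50 min on in Sunday's; at those readings starting material stands at 7.9 % or less. The plateaus are 14.8 % for Tuesday's run, 10.5 % for Wednesday's and 15.5 % for Sunday's.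

This looks contradictory. Between Tuesday's 46 µM of free catalyst and Sunday's 92 µM the plateau stands 0.7 points higher, yet between Wednesday's 23 µM and Tuesday's 46 µM, also a doubling, it stands 4.3 points higher, which is more. But the second comparison is not a clean one, since Wednesday's run stood at 31 °C and Tuesday's at 20 °C.

So the difference between Tuesday's and Sunday's runs, both at 20 °C, can be treated as a correction. Read from these scattered plateaus, it is a factor of 1.05 per doubling, and on the assumption of the same factor for the lower doubling, Wednesday's plateau is reckoned at 11.0 % for 46 µM of free catalyst. The remaining ratio, 1.35, is then put down to temperature. Taking the fall as exponential in temperature, it gives 25.7 K as the halving span, the temperature rise that takes the plateau of target, with everything charged together at the start, to half.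

Noon has Tuesday's charge, so the span carries Tuesday's plateau to 25 °C and gives 12.9 %. The dosed flasks have the same amounts but differ in how they go in, and they lie outside this reckoning.

The forecast named noon as best, with 12.8 % for noon against the 12.9 % reckoned here, 5.2 % for autumn, 2.6 % for winter, 12 % for summer and 0.6 % for spring, on the ground “Feeding starting material therefore hurts”.

The flasks give 13.1 % for noon, 12.8 % for autumn, 8.20 % for winter, 15.1 % for summer and 8.44 % for spring, so summer stands highest.

    starting material + free catalyst ⇌ free catalyst + open intermediate (K = 0.510, k = 1930 /M/s, Ea = 41.0 kJ/mol, ΔH = −20.0 kJ/mol)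
    second catalyst + open intermediate ⇌ catalyst intermediate (K = 23.0 /M, k = 16.6 /M/s, Ea = 47.0 kJ/mol, ΔH = −57.0 kJ/mol)
    partner + catalyst intermediate → second catalyst + target (k = 810 /M/s, Ea = 35.0 kJ/mol)
    partner → decomposition product (k = 7.49 × 10⁻⁶ /s, Ea = 109 kJ/mol)
    starting material + target → side product (k = 5.46 /M/s, Ea = 43.0 kJ/mol)
    (constants at 25 °C)

Noon lies 0.20 points above the reckoned plateau. The neighbouring flask is winter kept at 50 °C. Carried as a trial onto winter's portioned charge and beyond the temperatures of the runs, the halving span takes winter's 8.20 % at 25 °C to 4.18 %. The neighbour ends lower than that, with 2.38 % of target and 97.6 % of side product. Its limiting reagent, starting material, stands at 0 %, while partner stands at 43 % of its own charge.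

The readings stem from a simulated flask on assumed constants; noise was put on by code.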